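At early times the grey run (1 mol%, 6 °C) holds more target than isomer of the product: 56.9% against 30.6% at 4.00 h, with 12.4% of the substrate still there. By 12.0 h the isomer stands at 47.1% and the target at 53.0%, and from there up to 48.0 h the grey readings of target lie between 52.7% and 55.5% and those of the isomer between 46.0% and 47.5%, against a scatter of 1 percentage point. The ochre run (4 mol%, 20 °C) is level from its first reading, but with the order reversed.

| flask | substrate | free catalyst | temperature | remark | time |
|---|---|---|---|---|---|
| grey | 0.20 M | 1 mol% | 6 °C | run made earlier |  |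
| ochre | 0.20 M | 4 mol% | 20 °C | run made earlier |  |
| winter | 0.20 M | 2 mol% | 0 °C |  | 50 h |
| noon | 0.20 M | 2 mol% | 25 °C |  | 50 h |

| run | time / h | target / % | catalyst intermediate B / % | isomer of the product / % | catalyst intermediate A / % | substrate / % |
|---|---|---|---|---|---|---|
| grey | 4.00 | 56.9 | 0 | 30.6 | 0 | 12.4 |
| grey | 6.00 | 56.2 | 1.1 | 41.5 | 0 | 0 |
| grey | 12.0 | 53.0 | 0 | 47.1 | 1.4 | 0.4 |
| grey | 20.0 | 52.7 | 0.2 | 47.5 | 0 | 1.9 |
| grey | 30.0 | 55.3 | 0.5 | 46.2 | 0.6 | 0 |
| grey | 48.0 | 55.5 | 1.8 | 46.0 | 0 | 0 |
| ochre | 3.00 | 44.8 | 0 | 55.9 | 0 | 0.2 |
| ochre | 6.00 | 44.5 | 0 | 54.3 | 0 | 0.7 |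
| ochre | 10.0 | 44.4 | 0.7 | 57.1 | 0 | 0 |
| ochre | 12.0 | 43.9 | 0.2 | 55.4 | 0 | 0 |
| ochre | 15.0 | 45.7 | 0 | 55.4 | 0 | 0 |
| ochre | 20.0 | 42.2 | 0 | 55.7 | 1.3 | 0.1 |

(each reading ± 1 percentage point)

1. which of these there is most of at the end, counted by the substrate in it, winter (catalyst intermediate B / target / substrate / isomer of the product / catalyst intermediate A)
2. which of these there is most of at the end, counted by the substrate in it, noon (catalyst intermediate B / target / substrate / isomer of the product / catalyst intermediate A)
3. amount of the one of these that there is most of at the end, in percent of the substrate charged, winter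
4. amount of the one of these that there is most of at the end, in percent of the substrate charged, noon

For winter and noon the decision is what to change. Grey is flat from 12.0 h, well before 50 h, at half the loading of the new flasks, so time and catalyst are left as charged. Winter is colder than grey, so this is a risk taken knowingly. Temperature then has to choose the product, if the plateau is an equilibrium (thermodynamic control).

The plateau ratio c(isomer)/c(target) reads 0.863 in grey and 1.26 in ochre. The two runs differ in loading too, so reading the shift as temperature is an assumption. Taking the logarithm of the ratio as straight in inverse temperature gives a slope of 2200 K. The line reaches a ratio of one at 11.3 °C, the crossing temperature: the temperature at which target hands the lead to the isomer. Winter lies below it and noon above it. This reckoning gives winter 57.9% target and noon 58.8% isomer.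

The forecast names target at 59% for winter and isomer of the product at 59% for noon, reasoning “so target looks kinetic and the plateau looks like an equilibrium rather than a fixed selectivity”. It picks the same species as the reckoning above, and its two amounts are higher than the reckoned ones.

Winter ends with 57.8% target, and noon with 58.6% isomer of the product.

    catalyst intermediate B → free catalyst + target (k = 0.310 min⁻¹, Ea = 73.0 kJ mol⁻¹)
    substrate + free catalyst → catalyst intermediate A (k = 7.40 M⁻¹ min⁻¹, Ea = 58.0 kJ mol⁻¹)
    target ⇌ isomer of the product (K = 0.730, k = 0.00250 min⁻¹, Ea = 83.0 kJ mol⁻¹, ΔH = 18.0 kJ mol⁻¹)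
    substrate + free catalyst → spent catalyst (k = 0.00570 M⁻¹ min⁻¹, Ea = 73.0 kJ mol⁻¹)
    catalyst intermediate A → catalyst intermediate B (k = 16.0 min⁻¹, Ea = 63.0 kJ mol⁻¹)
    (constants at 0 °C)

For the noon answer to turn, its temperature has to cross 11.3 °C, where target and isomer hold the same at the end. The crossing temperature of 11.3 °C carries to a flask like noon kept at 40 °C: with the slope 2200 K, c(isomer)/c(target) comes to 2.03, which puts target at 33.0%. That flask ends with target at 33.2%.

(The runs are calculated from invented constants, and the scatter is random.)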